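**Retrosynthetic overview**
1. Target 11 ⇐ silyl peroxyketal bis-endoperoxide 10, by acid-catalysed exchange of OSi for OMe at C6 in the same flask.
2. 10 ⇐ achiral tetraene 8: all four ring C–O bonds come from one radical-cation chain oxygenation with triplet O2 under a chiral counteranion; ring B (silyloxy diene) forms first, ring A ((E,E)-diene) second.
3. 8 ⇐ trienone 6, by O-silylation of the extended (γ) dienolate.
4. 6 ⇐ enone 4 + (E)-pentenylboronic acid 5 (oxidative Heck); 4 ⇐ methyl pent-4-ynoate 1 + hex-5-enoyl chloride 2 (hydrozirconation/acylation).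

Assumption: the antipode of the chiral counteranion that delivers the (3R,10R,13S) series has to be found in a screening run.
Numbering: C1–C16 follow the hexadecanoate chain (C1 = ester carbon); the target is (3R,6S,10R,13S).

Step 1
Reactants: 1 methyl pent-4-ynoate; 2 hex-5-enoyl chloride
Product: 4 methyl (4E)-6-oxoundeca-4,10-dienoate, via alkenylzirconocene chloride 3 (not isolated)
Conditions: Cp2Zr(H)Cl (1.1 equiv), CH2Cl2, 0 °C to rt, 20 min; then CuBr·SMe2 (10 mol %), 2 (1.1 equiv), rt
Reagents that add atoms: none
Why: syn, anti-Markovnikov hydrozirconation of the terminal alkyne (faster than hydride attack on the methyl ester) gives the (E)-alkenylzirconocene, and copper-catalysed acylation of this organozirconium by the acid chloride forms the C5–C6 bond with retention of the E geometry; no stereocentre is made.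

Step 2
Reactants: 4 methyl (4E)-6-oxoundeca-4,10-dienoate; 5 [(1E)-pent-1-en-1-yl]boronic acid
Product: 6 methyl (4E,10E,12E)-6-oxohexadeca-4,10,12-trienoate
Conditions: Pd(OAc)2 (10 mol %), 1,2-bis(phenylsulfinyl)ethane (10 mol %), 1,4-benzoquinone (2 equiv), AcOH (4 equiv), 1,4-dioxane, rt
Reagents that add atoms: none
Why: oxidative boron Heck reaction, in which the alkenyl–Pd species from transmetalation adds to the CH2 end of the terminal alkene and β-hydride elimination toward the new vinyl group gives the conjugated (10E,12E)-diene with the pentenyl geometry retained, while benzoquinone reoxidises zerovalent palladium and the electron-poor internal enone is left alone.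

Step 3
Reactants: 6 methyl (4E,10E,12E)-6-oxohexadeca-4,10,12-trienoate
Product: 8 methyl (3E,5Z,10E,12E)-6-[(tert-butyldimethylsilyl)oxy]hexadeca-3,5,10,12-tetraenoate, via extended potassium dienolate 7 (not isolated)
Conditions: KN(SiMe3)2 (1.05 equiv), THF, −78 °C, then −20 °C, 1 h; tert-butyldimethylsilyl trifluoromethanesulfonate (1.2 equiv), −78 °C
Reagents that add atoms: tert-butyldimethylsilyl trifluoromethanesulfonate, CC(C)(C)[Si](C)(C)OS(=O)(=O)C(F)(F)F
Why: thermodynamic enolate formation followed by O-silylation, in which the kinetically formed cross-conjugated α′-enolate equilibrates through HN(SiMe3)2 to the more delocalised extended dienolate (γ-deprotonation at C3, new C3=C4 bond E, oxygen cis to C4) and the hard silyl triflate traps it on oxygen to give the 1-silyloxy-1,3-diene that ring B needs; the C5 geometry is of no consequence because C6 is reset in step 4.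

Step 4
Reactants: 8 methyl (3E,5Z,10E,12E)-6-[(tert-butyldimethylsilyl)oxy]hexadeca-3,5,10,12-tetraenoate
Product: 11 methyl 2-[(3R,6S)-6-methoxy-6-{3-[(3R,6S)-6-propyl-3,6-dihydro-1,2-dioxin-3-yl]propyl}-3,6-dihydro-1,2-dioxin-3-yl]acetate, via ring B mono-endoperoxide 9 (not isolated), via silyl peroxyketal bis-endoperoxide 10 (not isolated)
Conditions: O2 (1 atm), 2,4,6-triphenylpyrylium salt of the imidodiphosphorimidate anion from 3,3′-bis[3,5-bis(trifluoromethyl)phenyl]-1,1′-bi-2-naphthol with an N-trifluoromethylsulfonyl core (3 mol %, antipode chosen for the (3R,10R,13S) series), CH2Cl2, −78 °C, 420 nm LEDs; then MeOH, pyridinium p-toluenesulfonate (10 mol %), −40 to 0 °C, held until the C6 epimer ratio is constant; chromatography on silica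
Reagents that add atoms: dioxygen, O=O; methanol, CO
Why: Proposed new method: photoinduced electron transfer to excited 2,4,6-triphenylpyrylium (a sensitiser that makes neither singlet oxygen nor superoxide) turns first the electron-rich silyloxy diene and then the (E,E)-dialkyl diene into radical cations held as contact ion pairs in the confined chiral anion; triplet O2 adds to a diene terminus and the peroxyl radical closes on the same face onto the (Z)-allyl cation of the s-cis conformer (replenished by degenerate electron exchange with neutral diene) in the enantio-determining step, and the dioxine radical cation then oxidises the next diene and carries the chain, so that the anion sets C3, C10 and C13 and the E,E geometry fixes the cis relationship at C10/C13; the closing acid-catalysed exchange of the silyl peroxyketal with methanol runs through a peroxycarbenium ion, so C6 is set by equilibration of the two methyl peroxyketals, which are expected in comparable amounts because the methoxy group can sit pseudoaxial (anomeric) in both, and 11 (methoxy trans to CH2CO2Me) is separated on silica while the C6-epimeric fraction is returned to the same MeOH/acid conditions; the closest known reaction types are the aminium-salt-initiated radical-cation chain oxygenation of 1,3-dienes with triplet oxygen (Barton–Haynes endoperoxidation), pyrylium-photocatalysed radical-cation endoperoxidations, asymmetric counteranion-directed photoredox radical-cation cycloadditions and the acid-catalysed ketalisation of 3,6-dihydro-1,2-dioxin-3-ols to epimeric peroxyketals.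

**Compound list**
1 | methyl pent-4-ynoate | C#CCCC(=O)OC | starting material
2 | hex-5-enoyl chloride | C=CCCCC(=O)Cl | starting material
3 | chlorobis(cyclopentadienyl)[(1E)-5-methoxy-5-oxopent-1-en-1-yl]zirconium | COC(=O)CC/C=C/[Zr](Cl)(C1C=CC=C1)C1C=CC=C1 | intermediate
4 | methyl (4E)-6-oxoundeca-4,10-dienoate | C=CCCCC(=O)/C=C/CCC(=O)OC | intermediate
5 | [(1E)-pent-1-en-1-yl]boronic acid | CCC/C=C/B(O)O | starting material
6 | methyl (4E,10E,12E)-6-oxohexadeca-4,10,12-trienoate | CCC/C=C/C=C/CCCC(=O)/C=C/CCC(=O)OC | intermediate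
7 | potassium (3E,5Z,10E,12E)-1-methoxy-1-oxohexadeca-3,5,10,12-tetraen-6-olate | CCC/C=C/C=C/CCC/C([O-])=C/C=C/CC(=O)OC.[K+] | intermediate
8 | methyl (3E,5Z,10E,12E)-6-[(tert-butyldimethylsilyl)oxy]hexadeca-3,5,10,12-tetraenoate | CCC/C=C/C=C/CCC/C(O[Si](C)(C)C(C)(C)C)=C/C=C/CC(=O)OC | intermediate
9 | methyl 2-[(3R,6R)-6-[(tert-butyldimethylsilyl)oxy]-6-[(4E,6E)-deca-4,6-dien-1-yl]-3,6-dihydro-1,2-dioxin-3-yl]acetate (silyloxy trans to CH2CO2Me) | CCC/C=C/C=C/CCC[C@@]1(O[Si](C)(C)C(C)(C)C)C=C[C@@H](CC(=O)OC)OO1 | intermediate
10 | methyl 2-[(3R,6R)-6-[(tert-butyldimethylsilyl)oxy]-6-{3-[(3R,6S)-6-propyl-3,6-dihydro-1,2-dioxin-3-yl]propyl}-3,6-dihydro-1,2-dioxin-3-yl]acetate (ring A cis; silyloxy trans to CH2CO2Me) | CCC[C@H]1C=C[C@@H](CCC[C@@]2(O[Si](C)(C)C(C)(C)C)C=C[C@@H](CC(=O)OC)OO2)OO1 | intermediate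
11 | methyl 2-[(3R,6S)-6-methoxy-6-{3-[(3R,6S)-6-propyl-3,6-dihydro-1,2-dioxin-3-yl]propyl}-3,6-dihydro-1,2-dioxin-3-yl]acetate (ring A cis; OMe trans to CH2CO2Me) | CCC[C@H]1C=C[C@@H](CCC[C@@]2(OC)C=C[C@@H](CC(=O)OC)OO2)OO1 | target

**Step count and risk**
Total step count: 4. Longest linear sequence: 4 steps (1 → 4 → 6 → 8 → 11).

Steps most likely to fail, most serious first:

Step 4. Four things can go wrong. Open-chain diene radical cations are mostly s-trans and may give open-chain hydroperoxides. The silyloxy diene radical cation may lose the silyl group. The level of induction by the chiral anion is unproven. The closing exchange gives both C6 epimers, so each pass delivers only part of the material as 11 and the rest has to be re-equilibrated.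

Fallback, setting out from 8 and coming back at 11: sensitised singlet-oxygen double [4+2] cycloaddition (tetraphenylporphyrin, O2, visible light, CH2Cl2, −78 °C). This is pericyclic, so the s-cis conformers are reached by ordinary bond rotation and ring A is formed cis, but there is no enantiocontrol. It gives methyl 2-[6-[(tert-butyldimethylsilyl)oxy]-6-[3-(6-propyl-3,6-dihydro-1,2-dioxin-3-yl)propyl]-3,6-dihydro-1,2-dioxin-3-yl]acetate F1 as a stereoisomer mixture. Exchange with MeOH and pyridinium p-toluenesulfonate gives methyl 2-[6-methoxy-6-[3-(6-propyl-3,6-dihydro-1,2-dioxin-3-yl)propyl]-3,6-dihydro-1,2-dioxin-3-yl]acetate F2 as a stereoisomer mixture. From this, 11 is isolated by silica chromatography (C6 epimers) and preparative chiral-phase HPLC.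

Step 3. Silylation may occur from the α′-enolate, or the enolate may add to traces of neutral enone during equilibration.

Fallback, setting out from 6 and coming back at 11: the dienol ether is avoided and regiochemistry is enforced by an intramolecular hydrogen shift. The chiral pyrylium ion pair (enantiomer chosen for the configuration of F3) and O2 of step 4, applied to 6, oxygenate only the (E,E)-diene (the enone is not oxidised) and give methyl (4E)-6-oxo-9-[(3R,6S)-6-propyl-3,6-dihydro-1,2-dioxin-3-yl]non-4-enoate F3. Irradiation through Pyrex under O2 with tetraphenylporphyrin (CH2Cl2, −20 °C) isomerises the enone to Z, and a 1,5-hydrogen shift from C3 gives the dienol, which is captured by singlet oxygen as methyl 2-[6-hydroxy-6-{3-[(3R,6S)-6-propyl-3,6-dihydro-1,2-dioxin-3-yl]propyl}-3,6-dihydro-1,2-dioxin-3-yl]acetate F4 (both C3 configurations). MeOH with pyridinium p-toluenesulfonate then gives methyl 2-[6-methoxy-6-{3-[(3R,6S)-6-propyl-3,6-dihydro-1,2-dioxin-3-yl]propyl}-3,6-dihydro-1,2-dioxin-3-yl]acetate F5 as the ring B stereoisomer mixture, from which 11 is separated by silica chromatography and preparative chiral-phase HPLC.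

Step 2. Pd–H chain walking can give skipped or branched dienes and erode the E,E geometry.

Fallback, setting out from 4 and coming back at 6: the diene is assembled by cross-coupling of two preformed (E)-alkenyl partners. Selective ozonolysis of the terminal alkene (O3, CH2Cl2/pyridine, −78 °C; then PPh3) gives methyl (4E)-6,10-dioxodec-4-enoate F6. Takai olefination of the aldehyde (CrCl2, CHI3, THF, 0 °C) gives methyl (4E,10E)-11-iodo-6-oxoundeca-4,10-dienoate F7. Suzuki–Miyaura coupling with 5 (Pd(PPh3)4, aqueous K3PO4, THF, rt) gives 6 with both alkene geometries fixed by the partners.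

**Further compounds**
F1 | step 4 | methyl 2-[6-[(tert-butyldimethylsilyl)oxy]-6-[3-(6-propyl-3,6-dihydro-1,2-dioxin-3-yl)propyl]-3,6-dihydro-1,2-dioxin-3-yl]acetate (stereoisomer mixture) | CCCC1C=CC(CCCC2(O[Si](C)(C)C(C)(C)C)C=CC(CC(=O)OC)OO2)OO1
F2 | step 4 | methyl 2-[6-methoxy-6-[3-(6-propyl-3,6-dihydro-1,2-dioxin-3-yl)propyl]-3,6-dihydro-1,2-dioxin-3-yl]acetate (stereoisomer mixture containing 11) | CCCC1C=CC(CCCC2(OC)C=CC(CC(=O)OC)OO2)OO1
F3 | step 3 | methyl (4E)-6-oxo-9-[(3R,6S)-6-propyl-3,6-dihydro-1,2-dioxin-3-yl]non-4-enoate | CCC[C@H]1C=C[C@@H](CCCC(=O)/C=C/CCC(=O)OC)OO1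
F4 | step 3 | methyl 2-[6-hydroxy-6-{3-[(3R,6S)-6-propyl-3,6-dihydro-1,2-dioxin-3-yl]propyl}-3,6-dihydro-1,2-dioxin-3-yl]acetate (mixture at C3 and C6 of ring B) | CCC[C@H]1C=C[C@@H](CCCC2(O)C=CC(CC(=O)OC)OO2)OO1
F5 | step 3 | methyl 2-[6-methoxy-6-{3-[(3R,6S)-6-propyl-3,6-dihydro-1,2-dioxin-3-yl]propyl}-3,6-dihydro-1,2-dioxin-3-yl]acetate (ring B stereoisomer mixture containing 11) | CCC[C@H]1C=C[C@@H](CCCC2(OC)C=CC(CC(=O)OC)OO2)OO1
F6 | step 2 | methyl (4E)-6,10-dioxodec-4-enoate | O=CCCCC(=O)/C=C/CCC(=O)OC
F7 | step 2 | methyl (4E,10E)-11-iodo-6-oxoundeca-4,10-dienoate | I/C=C/CCCC(=O)/C=C/CCC(=O)OC
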